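I counted what was missing.

| flask | solid substrate | temperature | remark | time |
|---|---|---|---|---|
| maple | 0.050 M | 50 °C | the very flask that is asked about, followed so far |  |
| cedar | 0.050 M | 45 °C | run made earlier |  |
| flask | 0.050 M | 50 °C |  | 3.0 min |

- maple (time / min: target / %, solid substrate / %): 0.667: 23.5, 37.2; 1.33: 31.7, 0; 2.00: 21.0, 0; 2.50: 19.0, 0.7; 3.00: 16.9, 0.4
- cedar (time / min: target / %, solid substrate / %): 0.667: 20.7, 39.6; 1.33: 31.0, 0; 2.00: 25.1, 0.8; 2.50: 18.5, 2.4; 3.00: 18.0, 1.0

(standard deviation of a reading: 1 percentage point)

- Wednesday's: at 3.0 min take out 90% of the target then present, then wait 1.5 min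
- Friday's: change nothing and wait 1.5 min more
- Thursday's: at 3.0 min raise the temperature by 20 K, then wait 1.5 min

- as a solid, counted per litre of solution: solid substrate
- removed target is counted in
- at the start none of the solid substrate is in solution

- target, in percent of the solid substrate first charged, at 3.0 min
- which option adds most target ("none" when 2 percentage points or less is all one gets) (Wednesday's / Friday's / Thursday's / none)
- target present, with what was taken out counted in, in percent of the solid substrate first charged, after Friday's
- target present, with what was taken out counted in, in percent of the solid substrate first charged, after Thursday's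

In maple at 3.00 min, target read 16.9% and solid substrate 0.4%, so I took the rest of the charge to be dissolved in some form I could not read. I took 16.9% as my answer for now. I called target divided by that unread remainder the holding ratio, which read 0.204 in maple; if maple was at rest, this reading serves as an apparent equilibrium constant.

I assumed the ratio would return after a disturbance. For Wednesday's, my first answer was that target refills what is removed, 15 percentage points. Putting that back in, the flask then holds less of the charge, so by the same ratio target settles lower and my estimate of the gain is 13 points.

Then I turned the question round. For Thursday's to beat that, heating must lift the ratio to 0.421, a factor of 2.06. Spread as equal factors over 4 temperature steps, each as wide as the gap between cedar and maple, each is 1.20, which the step from cedar to maple should show. Cedar's ratio was 0.222, so the step read 0.919, less than needed. But cedar's 25.1% against maple's 21.0% at 2.00 min warned me that cedar might not have been at rest. I chose Wednesday's, with that doubt.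

The forecast gave 17.3% (16.2% to 18.4%), 15.5% for Friday's and 13.5% for Thursday's, since “heating probably lowers target”; it also chose Wednesday's.

The flask gave 18.0%, 17.0% after Friday's and 51.5% after Thursday's, so the best option was Thursday's.

    starting material ⇌ target (K = 1.40, k = 0.103 s⁻¹, Ea = 75.0 kJ mol⁻¹, ΔH = 59.0 kJ mol⁻¹)
    starting material ⇌ isomer of the product (K = 5.90, k = 0.00536 s⁻¹, Ea = 94.0 kJ mol⁻¹, ΔH = −21.0 kJ mol⁻¹)
    target ⇌ isomer of the product (k = 0.0280 s⁻¹, Ea = 84.0 kJ mol⁻¹)
    solid substrate ⇌ starting material, rate k4*(cs4 - [starting material]) while solid is left; crystals form when [starting material] > cs4 (solubility = 43.0 mM, k = 0.0227 s⁻¹)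
    (constants at 50 °C)

Thursday's took the ratio from 0.220 to 1.06, a factor of 4.83, more than the 2.06 required. The same count on the neighbouring flask, read at 2.0 min, leaves 77.9% unread beside target's 22.1%; that flask held it as starting material 16.6% and isomer of the product 61.3%. Its ratio was 0.284, higher than the 0.203 of the flask at 30.0 min.

The earlier runs and the new flask stem from a simulated flask for substances that don't exist.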